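The plan rests on cutting the pyranone of the flavone unit back to its benzo ring, a 2-arylphloroglucinol. In the 5-O-methyl 1,3-diol a mirror plane runs through the biaryl carbon C2 and C5. C4 and C6 are therefore equivalent and mono-iodination is unambiguous. The precursor carries iodine between the C3 hydroxyl and the C5 methoxy group, and a benzyl-protected 5-chloro-2-hydroxyphenyl group at C2. One palladium-catalysed operation joins it with CO and 4-ethynylanisole, forms C4–C4a, C3–C4 and O1–C2, and can give only the 8-aryl flavone. Chlorine later becomes boron, and a rhodium-catalysed asymmetric addition to a ring A chromone sets the 2S flavanone centre.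

Key step: step 6

Assumption: in step 13 the sense of induction is taken to follow that of cyclic enones, where an (S)-configured biaryl bisphosphine on rhodium gives the S product (the CIP order at flavanone C2 keeps the same descriptor); if the opposite face were attacked, the (R)-ligand would be used.
Assumption: rotation about the C8–aryl bond is taken as fast at room temperature, so the biaryl axis is no stereo-element, in line with the target SMILES.

Step 1
Reactants: 1 5-methoxyresorcinol
Product: 2 1-methoxy-3,5-bis(methoxymethoxy)benzene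
Conditions: NaH (2.4 equiv), MOMCl (2.4 equiv), DMF, 0 °C to rt
Reagents that add atoms: chloromethyl methyl ether, COCCl
Why: Williamson-type O-alkylation of both phenoxides by the hard electrophile MOMCl should give the bis-acetal, which hides the acidic protons and places two cooperating directing groups around C2.

Step 2
Reactants: 3 4-chloro-2-iodophenol
Product: 4 1-(benzyloxy)-4-chloro-2-iodobenzene
Conditions: BnBr, K2CO3, acetone, reflux
Reagents that add atoms: benzyl bromide, BrCc1ccccc1
Why: Williamson ether synthesis on an acidic halophenol is routine, benzyl is chosen because it outlasts the acidic MOM cleavage of step 4, and chlorine serves as a latent boron site that PPh3-ligated palladium does not touch.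

Step 3
Reactants: 2 1-methoxy-3,5-bis(methoxymethoxy)benzene, 4 1-(benzyloxy)-4-chloro-2-iodobenzene
Product: 7 2'-(benzyloxy)-5'-chloro-4-methoxy-2,6-bis(methoxymethoxy)-1,1'-biphenyl, via aryllithium 5 (not isolated), via arylzinc chloride 6 (not isolated)
Conditions: 2, n-BuLi, THF, 0 °C; ZnCl2, 0 °C to rt; then 4, Pd(PPh3)4 (5 mol %), 60 °C
Reagents that add atoms: n-butyllithium, [Li]CCCC (lithium, held in 5 only); zinc chloride, Cl[Zn]Cl (zinc and chlorine, held in 6 only)
Why: Directed ortho-metalation should take place at C2, the only position flanked by two chelating OMOM groups, and after lithium–zinc exchange the Negishi coupling engages only the C–I bond of 4 because the C–Cl bond does not undergo oxidative addition with this catalyst.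

Step 4
Reactants: 7 2'-(benzyloxy)-5'-chloro-4-methoxy-2,6-bis(methoxymethoxy)-1,1'-biphenyl
Product: 8 2-[2-(benzyloxy)-5-chlorophenyl]-5-methoxybenzene-1,3-diol
Conditions: conc. HCl (cat.), MeOH, 50 °C
Reagents that add atoms: none
Why: Acid-catalysed acetal exchange with methanol removes both MOM groups, leaves the benzyl ether, methyl ether and aryl chloride untouched, and uncovers the mirror-symmetric diol.

Step 5
Reactants: 8 2-[2-(benzyloxy)-5-chlorophenyl]-5-methoxybenzene-1,3-diol
Product: 9 2-[2-(benzyloxy)-5-chlorophenyl]-4-iodo-5-methoxybenzene-1,3-diol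
Conditions: NIS (1.0 equiv), MeCN, −30 °C to 0 °C, dark
Reagents that add atoms: N-iodosuccinimide, O=C1CCC(=O)N1I
Why: Electrophilic aromatic iodination goes to the trioxygenated ring, by far the most electron-rich arene, and since C4 and C6 are equivalent one equivalent of NIS at low temperature can give only one mono-iodide.

Step 6
Reactants: 9 2-[2-(benzyloxy)-5-chlorophenyl]-4-iodo-5-methoxybenzene-1,3-diol, 10 4-ethynylanisole, 11 carbon monoxide
Product: 14 8-[2-(benzyloxy)-5-chlorophenyl]-7-hydroxy-5-methoxy-2-(4-methoxyphenyl)-4H-chromen-4-one, via ynone 12 (not isolated), via enaminone 13 (not isolated)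
Conditions: PdCl2(PPh3)2 (5 mol %), CO (1 atm), Et2NH/DMF, 60 °C, no copper salt
Reagents that add atoms: diethylamine, CCNCC (nitrogen and ethyl groups, held in 13 only and released again on ring closure)
Why: Zerovalent palladium formed in the flask inserts into the C–I bond of 9, migratory insertion of CO gives an aroyl complex of divalent palladium, and amine-assisted transfer of the alkyne with reductive elimination gives ynone 12, which creates C4–C4a and C3–C4. Diethylamine adds to 12 to give the push–pull enaminone 13, whose β-carbon is attacked by the ortho hydroxyl with loss of the amine, so that O1–C2 forms and the pyranone closes in a 6-endo sense by addition–elimination. The closest known reaction type is the palladium-catalysed carbonylative annulation of 2-iodophenols with terminal arylacetylenes to flavones in secondary-amine media, and no stereocentre is formed. Regiochemistry needs no external control, because iodine sits between the C3 hydroxyl and the C5 methyl ether, so the only oxygen that can close the ring is the one beside the biaryl carbon and the aryl group must end at C8, while the remote C1 hydroxyl cannot reach the ynone and emerges as the free 7-OH. Selectivity for C–I is secured by having chlorine as the only other halogen. Flavone over aurone (5-exo) is secured by the enaminone pathway, and direct alkynylation leading to a benzofuran is held back by leaving out copper and by the fast CO insertion of an electron-rich arylpalladium species.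

Step 7
Reactants: 14 8-[2-(benzyloxy)-5-chlorophenyl]-7-hydroxy-5-methoxy-2-(4-methoxyphenyl)-4H-chromen-4-one
Product: 15 8-[2-(benzyloxy)-5-chlorophenyl]-5,7-dimethoxy-2-(4-methoxyphenyl)-4H-chromen-4-one
Conditions: MeI, K2CO3, DMF, rt
Reagents that add atoms: iodomethane, CI
Why: Williamson methylation of the only free phenol, the acidic 7-OH, is unambiguous and installs the 7-methoxy group of the target.

Step 8
Reactants: 15 8-[2-(benzyloxy)-5-chlorophenyl]-5,7-dimethoxy-2-(4-methoxyphenyl)-4H-chromen-4-one
Product: 16 8-(5-chloro-2-hydroxyphenyl)-5-hydroxy-7-methoxy-2-(4-methoxyphenyl)-4H-chromen-4-one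
Conditions: BCl3 (5 equiv), pentamethylbenzene (3 equiv), CH2Cl2, −78 °C to 0 °C; then H2O
Reagents that add atoms: none
Why: In this chelation-directed Lewis-acid dealkylation BCl3 held between the C4 carbonyl and the peri oxygen cleaves only the 5-methyl ether among the three methyl ethers, the benzyl ether falls at the same time with pentamethylbenzene trapping the benzyl cation, and doing this now keeps strong Lewis acid away from the later flavanone centre, whose para-oxygenated 2-aryl group would favour ring opening.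

Step 9
Reactants: 16 8-(5-chloro-2-hydroxyphenyl)-5-hydroxy-7-methoxy-2-(4-methoxyphenyl)-4H-chromen-4-one
Product: 17 5-(benzyloxy)-8-[2-(benzyloxy)-5-chlorophenyl]-7-methoxy-2-(4-methoxyphenyl)-4H-chromen-4-one
Conditions: BnBr (3 equiv), K2CO3, DMF, 70 °C
Reagents that add atoms: benzyl bromide, BrCc1ccccc1
Why: Exhaustive Williamson benzylation under warm carbonate conditions caps both the free phenol and the hydrogen-bonded 5-OH, which removes a chelating peri-hydroxyketone that could tie up rhodium in step 13 and leaves only hydrogenolysable groups for the end.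

Step 10
Reactants: 17 5-(benzyloxy)-8-[2-(benzyloxy)-5-chlorophenyl]-7-methoxy-2-(4-methoxyphenyl)-4H-chromen-4-one
Product: 18 {4-(benzyloxy)-3-[5-(benzyloxy)-7-methoxy-2-(4-methoxyphenyl)-4-oxo-4H-chromen-8-yl]phenyl}boronic acid
Conditions: B2(OH)4 (3 equiv), second-generation XPhos palladacycle PdCl(XPhos)(2'-aminobiphenyl-2-yl) (2 mol %), XPhos (4 mol %), KOAc (3 equiv), EtOH/THF, 80 °C
Reagents that add atoms: tetrahydroxydiboron, OB(O)B(O)O
Why: Miyaura-type borylation of aryl chlorides with tetrahydroxydiboron and an XPhos-ligated palladium catalyst is established for electron-rich substrates of the 4-chloroanisole type and gives the free boronic acid directly.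

Step 11
Reactants: 19 1-(2,6-dihydroxy-4-methoxyphenyl)ethan-1-one
Product: 20 1-[2-(benzyloxy)-6-hydroxy-4-methoxyphenyl]ethan-1-one
Conditions: BnBr (1.05 equiv), K2CO3, acetone, reflux
Reagents that add atoms: benzyl bromide, BrCc1ccccc1
Why: Williamson mono-benzylation should stop after one alkylation, since the two hydroxyls are equivalent and the remaining one is locked in a strong hydrogen bond to the ketone.

Step 12
Reactants: 20 1-[2-(benzyloxy)-6-hydroxy-4-methoxyphenyl]ethan-1-one
Product: 22 5-(benzyloxy)-7-methoxy-4H-chromen-4-one, via enaminone 21 (not isolated)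
Conditions: Me2NCH(OMe)2, toluene, 100 °C; then conc. HCl, CH2Cl2, rt
Reagents that add atoms: N,N-dimethylformamide dimethyl acetal, COC(OC)N(C)C
Why: Condensation of the methyl ketone with the formamide acetal gives the enaminone, which on acidification cyclises by attack of the ortho hydroxyl and loss of dimethylamine (enaminone route to 2,3-unsubstituted chromones).

Step 13
Reactants: 18 {4-(benzyloxy)-3-[5-(benzyloxy)-7-methoxy-2-(4-methoxyphenyl)-4-oxo-4H-chromen-8-yl]phenyl}boronic acid, 22 5-(benzyloxy)-7-methoxy-4H-chromen-4-one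
Product: 23 5-(benzyloxy)-8-{2-(benzyloxy)-5-[(2S)-5-(benzyloxy)-7-methoxy-4-oxo-3,4-dihydro-2H-chromen-2-yl]phenyl}-7-methoxy-2-(4-methoxyphenyl)-4H-chromen-4-one
Conditions: [RhCl(C2H4)2]2 (2.5 mol %), (S)-MeO-F12-BIPHEP [(S)-6,6'-dimethoxy-2,2'-bis{bis(3,4,5-trifluorophenyl)phosphino}-1,1'-biphenyl] (5.5 mol %), aq K3PO4 (0.2 equiv), toluene/H2O, 30 °C, 22 in excess (2 equiv)
Reagents that add atoms: none
Why: In this rhodium-catalysed asymmetric 1,4-addition of an arylboronic acid to a chromone (Hayashi–Miyaura reaction) the arylrhodium species bearing the (S)-bisphosphine inserts the C2=C3 bond from one face only, as with cyclic enones, which sets C2 as S, and the nearly neutral two-phase medium near room temperature avoids ring opening of the flavanone.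

Step 14
Reactants: 23 5-(benzyloxy)-8-{2-(benzyloxy)-5-[(2S)-5-(benzyloxy)-7-methoxy-4-oxo-3,4-dihydro-2H-chromen-2-yl]phenyl}-7-methoxy-2-(4-methoxyphenyl)-4H-chromen-4-one
Product: 24 target
Conditions: H2 (1 atm), 10 % Pd/C, THF/EtOAc, rt
Reagents that add atoms: none
Why: Catalytic hydrogenolysis of the three aryl benzyl ethers at 1 atm is faster than reduction of the flavone double bond or cleavage of the flavanone C2–O bond and involves neither acid nor base, so the 2S centre stays untouched.

Compound list
1 | 5-methoxyresorcinol (5-methoxybenzene-1,3-diol) | COc1cc(O)cc(O)c1 | starting material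
2 | 1-methoxy-3,5-bis(methoxymethoxy)benzene | COCOc1cc(OC)cc(OCOC)c1 | intermediate
3 | 4-chloro-2-iodophenol | Oc1ccc(Cl)cc1I | starting material
4 | 1-(benzyloxy)-4-chloro-2-iodobenzene | Clc1ccc(OCc2ccccc2)c(I)c1 | intermediate
5 | [4-methoxy-2,6-bis(methoxymethoxy)phenyl]lithium (not isolated) | [Li]c1c(OCOC)cc(OC)cc1OCOC | intermediate
6 | chloro[4-methoxy-2,6-bis(methoxymethoxy)phenyl]zinc (not isolated) | Cl[Zn]c1c(OCOC)cc(OC)cc1OCOC | intermediate
7 | 2'-(benzyloxy)-5'-chloro-4-methoxy-2,6-bis(methoxymethoxy)-1,1'-biphenyl | COCOc1cc(OC)cc(OCOC)c1-c1cc(Cl)ccc1OCc1ccccc1 | intermediate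
8 | 2-[2-(benzyloxy)-5-chlorophenyl]-5-methoxybenzene-1,3-diol | COc1cc(O)c(-c2cc(Cl)ccc2OCc2ccccc2)c(O)c1 | intermediate
9 | 2-[2-(benzyloxy)-5-chlorophenyl]-4-iodo-5-methoxybenzene-1,3-diol | COc1cc(O)c(-c2cc(Cl)ccc2OCc2ccccc2)c(O)c1I | intermediate
10 | 4-ethynylanisole | COc1ccc(C#C)cc1 | starting material
11 | carbon monoxide | [C-]#[O+] | starting material
12 | 1-{3-[2-(benzyloxy)-5-chlorophenyl]-2,4-dihydroxy-6-methoxyphenyl}-3-(4-methoxyphenyl)prop-2-yn-1-one (not isolated) | COc1ccc(C#CC(=O)c2c(OC)cc(O)c(-c3cc(Cl)ccc3OCc3ccccc3)c2O)cc1 | intermediate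
13 | (E)-1-{3-[2-(benzyloxy)-5-chlorophenyl]-2,4-dihydroxy-6-methoxyphenyl}-3-(diethylamino)-3-(4-methoxyphenyl)prop-2-en-1-one (not isolated, drawn E) | CCN(CC)/C(=C/C(=O)c1c(OC)cc(O)c(-c2cc(Cl)ccc2OCc2ccccc2)c1O)c1ccc(OC)cc1 | intermediate
14 | 8-[2-(benzyloxy)-5-chlorophenyl]-7-hydroxy-5-methoxy-2-(4-methoxyphenyl)-4H-chromen-4-one | COc1ccc(-c2cc(=O)c3c(OC)cc(O)c(-c4cc(Cl)ccc4OCc5ccccc5)c3o2)cc1 | intermediate
15 | 8-[2-(benzyloxy)-5-chlorophenyl]-5,7-dimethoxy-2-(4-methoxyphenyl)-4H-chromen-4-one | COc1ccc(-c2cc(=O)c3c(OC)cc(OC)c(-c4cc(Cl)ccc4OCc5ccccc5)c3o2)cc1 | intermediate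
16 | 8-(5-chloro-2-hydroxyphenyl)-5-hydroxy-7-methoxy-2-(4-methoxyphenyl)-4H-chromen-4-one | COc1ccc(-c2cc(=O)c3c(O)cc(OC)c(-c4cc(Cl)ccc4O)c3o2)cc1 | intermediate
17 | 5-(benzyloxy)-8-[2-(benzyloxy)-5-chlorophenyl]-7-methoxy-2-(4-methoxyphenyl)-4H-chromen-4-one | COc1ccc(-c2cc(=O)c3c(OCc5ccccc5)cc(OC)c(-c4cc(Cl)ccc4OCc6ccccc6)c3o2)cc1 | intermediate
18 | {4-(benzyloxy)-3-[5-(benzyloxy)-7-methoxy-2-(4-methoxyphenyl)-4-oxo-4H-chromen-8-yl]phenyl}boronic acid | COc1ccc(-c2cc(=O)c3c(OCc5ccccc5)cc(OC)c(-c4cc(B(O)O)ccc4OCc6ccccc6)c3o2)cc1 | intermediate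
19 | 1-(2,6-dihydroxy-4-methoxyphenyl)ethan-1-one | CC(=O)c1c(O)cc(OC)cc1O | starting material
20 | 1-[2-(benzyloxy)-6-hydroxy-4-methoxyphenyl]ethan-1-one | CC(=O)c1c(O)cc(OC)cc1OCc1ccccc1 | intermediate
21 | (E)-1-[2-(benzyloxy)-6-hydroxy-4-methoxyphenyl]-3-(dimethylamino)prop-2-en-1-one (not isolated) | CN(C)/C=C/C(=O)c1c(O)cc(OC)cc1OCc1ccccc1 | intermediate
22 | 5-(benzyloxy)-7-methoxy-4H-chromen-4-one | COc1cc(OCc2ccccc2)c2c(=O)ccoc2c1 | intermediate
23 | 5-(benzyloxy)-8-{2-(benzyloxy)-5-[(2S)-5-(benzyloxy)-7-methoxy-4-oxo-3,4-dihydro-2H-chromen-2-yl]phenyl}-7-methoxy-2-(4-methoxyphenyl)-4H-chromen-4-one | COc1ccc(-c2cc(=O)c3c(OCc7ccccc7)cc(OC)c(-c4cc([C@@H]5CC(=O)c6c(OCc8ccccc8)cc(OC)cc6O5)ccc4OCc9ccccc9)c3o2)cc1 | intermediate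
24 | 5-hydroxy-8-{2-hydroxy-5-[(2S)-5-hydroxy-7-methoxy-4-oxo-3,4-dihydro-2H-chromen-2-yl]phenyl}-7-methoxy-2-(4-methoxyphenyl)-4H-chromen-4-one | COc1ccc(-c2cc(=O)c3c(O)cc(OC)c(-c4cc([C@@H]5CC(=O)c6c(O)cc(OC)cc6O5)ccc4O)c3o2)cc1 | target

Total step count: 14. Longest linear sequence: 11 steps (1, 3, 4, 5, 6, 7, 8, 9, 10, 13, 14).

Steps most likely to fail

**Step 6.** Oxidative addition into the doubly ortho-substituted, very electron-rich C–I bond may be slow. Reductive loss of iodine, capture of the aroylpalladium species by diethylamine, or 5-exo closure could then take over. The fallback is the classical chalcone route without palladium. It sets out from diol 8, whose symmetry again leaves a single ring position.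
- Friedel–Crafts C-acetylation (Ac2O, BF3·OEt2) should give the acetophenone 1-{3-[2-(benzyloxy)-5-chlorophenyl]-2,4-dihydroxy-6-methoxyphenyl}ethan-1-one F1.
- Claisen–Schmidt condensation with 4-methoxybenzaldehyde (KOH, EtOH) should give the 2'-hydroxychalcone F2.
- Oxidative cyclisation (cat. I2, DMSO, 120 °C) closes the pyranone through the only hydroxyl ortho to the ketone.

The fallback comes back to the route at 14.

**Step 13.** Protodeboronation of the electron-rich arylrhodium species may outrun insertion into the peri-substituted chromone, since the boronic acid is the limiting partner. Facial selectivity may also erode with so large an aryl group. The fallback builds the flavanone by the chalcone route and resolves it. It sets out from 17 and 20.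
- Suzuki–Miyaura vinylation of 17 (potassium vinyltrifluoroborate, Pd(OAc)2, XPhos, K2CO3, THF/H2O, 80 °C) should give the styrene F3.
- Lemieux–Johnson cleavage (cat. OsO4, NaIO4, 2,6-lutidine, dioxane/H2O) should give the aldehyde F4.
- Claisen–Schmidt condensation with 20 (KOH, EtOH/THF, rt) should give the 2'-hydroxychalcone F5.
- Oxa-Michael closure (NaOAc, EtOH, reflux) should give the racemic flavanone F6.
- Preparative HPLC on a polysaccharide-carbamate chiral phase delivers the S enantiomer. The (2R)-flavanone F7 is returned to the equilibrium with F5 by mild base and cyclised again.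

The fallback comes back to the route at 23.

**Step 3.** Transmetalation and reductive elimination at the doubly ortho-substituted arylzinc may be sluggish, so that protodemetalation and homocoupling consume the partners. The fallback reverses the polarity and uses a Suzuki–Miyaura coupling. It sets out from 2.
- Compound 2 is lithiated as before to 5 and quenched with I2 to give 2-iodo-5-methoxy-1,3-bis(methoxymethoxy)benzene F8.
- F8 is coupled with commercial [2-(benzyloxy)-5-chlorophenyl]boronic acid F9 (PdCl2(dppf), K3PO4, dioxane/H2O, 80 °C).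

This boronic acid has only one ortho substituent and is stable to protodeboronation, and its chlorine is inert to this catalyst. The fallback comes back to the route at 7.

Further compounds
F1 | step 6 | 1-{3-[2-(benzyloxy)-5-chlorophenyl]-2,4-dihydroxy-6-methoxyphenyl}ethan-1-one | CC(=O)c1c(OC)cc(O)c(-c2cc(Cl)ccc2OCc2ccccc2)c1O
F2 | step 6 | (E)-1-{3-[2-(benzyloxy)-5-chlorophenyl]-2,4-dihydroxy-6-methoxyphenyl}-3-(4-methoxyphenyl)prop-2-en-1-one | COc1ccc(/C=C/C(=O)c2c(OC)cc(O)c(-c3cc(Cl)ccc3OCc3ccccc3)c2O)cc1
F3 | step 13 | 5-(benzyloxy)-8-[2-(benzyloxy)-5-ethenylphenyl]-7-methoxy-2-(4-methoxyphenyl)-4H-chromen-4-one | COc1ccc(-c2cc(=O)c3c(OCc5ccccc5)cc(OC)c(-c4cc(C=C)ccc4OCc6ccccc6)c3o2)cc1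
F4 | step 13 | 4-(benzyloxy)-3-[5-(benzyloxy)-7-methoxy-2-(4-methoxyphenyl)-4-oxo-4H-chromen-8-yl]benzaldehyde | COc1ccc(-c2cc(=O)c3c(OCc5ccccc5)cc(OC)c(-c4cc(C=O)ccc4OCc6ccccc6)c3o2)cc1
F5 | step 13 | 5-(benzyloxy)-8-{2-(benzyloxy)-5-[(E)-3-[2-(benzyloxy)-6-hydroxy-4-methoxyphenyl]-3-oxoprop-1-en-1-yl]phenyl}-7-methoxy-2-(4-methoxyphenyl)-4H-chromen-4-one | COc1ccc(-c2cc(=O)c3c(OCc7ccccc7)cc(OC)c(-c4cc(/C=C/C(=O)c5c(O)cc(OC)cc5OCc8ccccc8)ccc4OCc9ccccc9)c3o2)cc1
F6 | step 13 | racemic 5-(benzyloxy)-8-{2-(benzyloxy)-5-[5-(benzyloxy)-7-methoxy-4-oxo-3,4-dihydro-2H-chromen-2-yl]phenyl}-7-methoxy-2-(4-methoxyphenyl)-4H-chromen-4-one | COc1ccc(-c2cc(=O)c3c(OCc7ccccc7)cc(OC)c(-c4cc(C5CC(=O)c6c(OCc8ccccc8)cc(OC)cc6O5)ccc4OCc9ccccc9)c3o2)cc1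
F7 | step 13 | (2R)-enantiomer of 23 | COc1ccc(-c2cc(=O)c3c(OCc7ccccc7)cc(OC)c(-c4cc([C@H]5CC(=O)c6c(OCc8ccccc8)cc(OC)cc6O5)ccc4OCc9ccccc9)c3o2)cc1
F8 | step 3 | 2-iodo-5-methoxy-1,3-bis(methoxymethoxy)benzene | COCOc1cc(OC)cc(OCOC)c1I
F9 | step 3 | [2-(benzyloxy)-5-chlorophenyl]boronic acid | OB(O)c1cc(Cl)ccc1OCc1ccccc1
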